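# (2S,2''S)-3',8''-Biflavanone CNP0237714.1: ring A'' by vinylketene–siloxyalkyne benzannulation, both stereocentres by rhodium-catalysed aryl addition to chromones

## The problem

The target is a 3',8''-linked biflavanone. Unit 1 is a 5,7-dihydroxyflavanone (O1, C2–C8a, ring B = C1'–C6'). Unit 2 is a 5''-hydroxy-7''-methoxyflavanone (O1'', C2''–C8a'', aryl = C1'''–C6''') with a 4-hydroxyphenyl group at C2'', and ring B is bonded through C3' to C8'' of ring A''. The biaryl bond joins a carbon ortho to the C4' oxygen to a carbon lying between two oxygens (C7''–O and C8a''–O), so a cross-coupling would have to unite two hindered, electron-rich partners. Ring A'' is a phloroglucinol whose three oxygens must end up different (ring ether O1'', methyl ether at C7'', free hydroxyl at C5''), and its two unsubstituted carbons, C4a'' and C6'', must be told apart when the C4'' carbonyl is attached. The stereocentres C2 and C2'' (both S) are benzylic ether carbons β to a ketone and lie far apart across the biaryl, so neither can control the other and each needs external control. Both are lost by enolisation and retro-oxa-Michael opening to the 2'-hydroxychalcone, which base promotes readily, so they should be made late and kept away from base. Five phenols must be freed at the end beside one aryl methyl ether, which rules out global demethylation. The enabling feature is ring A'' itself: a 1,3,5-trioxygenated benzene with the aryl group on C8'' between two oxygens and hydrogens at C4a'' and C6'' is the phenol formed when a 3-alkoxy vinylketene (C7''–O, C4a'', C5''–O, C6'') combines with an aryl siloxyalkyne (C8'', C8a''–O), each oxygen arriving with a different substituent.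

## Retrosynthesis

**Target 27 to 26.** The last cut removes five O-alkyl bonds: three benzyl ethers, the isopropyl ether at C4' and the ethyl ether at C5''. All five fall to BCl3, which spares an unchelated aryl methyl ether, so the precursor is the fully protected biflavanone 26. The forward step must be free of base and must leave C7''–OMe alone.

**26 to boronic acid 21 and chromone 25.** Unit 1 is cut at C2–C1'. The neighbouring cut, O1–C2, would mean an oxa-Michael closure of a 2'-hydroxychalcone. That closure is reversible, is itself the racemisation pathway, and is not reliably enantioselective for chalcones without an activating group. Aryl transfer to a chromone forms a C–C bond irreversibly under neutral conditions. The achiral partner 25 comes in two steps from 1-(2,4,6-trihydroxyphenyl)ethan-1-one 22 through the dibenzyl ether 23. The forward reaction must set C2 by ligand control alone, since C2'' is too far away to help or hinder.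

**21 to 20 to chloride 19.** The C1'–B bond is traced to C1'–Cl. A chlorine on ring B is the one latent boron that survives organolithium reagents, thermolysis and Lewis acids. This is why ring B carries chlorine and not a masked aldehyde. The borylation is asked not to disturb C2''.

**19 to chromone 17 and boronic acid 18.** Unit 2 is cut in the same way at C2''–C1'''. It is closed before unit 1 because the chromone has to be built by enaminone condensation, which would also attack the C3 methylene of an existing flavanone. The chlorine on ring B is inert to the rhodium catalyst.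

**17 to ketone 15 to phenol 13.** The chromone loses C2'' (one carbon from a formamide acetal) and then the acetyl group at C4a''. The acylation must go ortho to the C8a'' hydroxyl and not to C6''; chelation of the ortho-hydroxy ketone is the lever.

**13 to 12 to 11.** These cuts are the O-methyl bond at C7'' and the O-silyl bond at C8a''. In 11 the two oxygens flanking the aryl group are already different (free OH and silyl ether), so methylation followed by desilylation needs no selectivity.

**11 to siloxyalkyne 5 and cyclobutenone 6 (key disconnection).** Ring A'' is cut at C7''–C8'', C4a''–C8a'' and C6''–C7''. The alternative, a cross-coupling at C8'', would face two ortho oxygens on one partner and would still leave three oxygens to be differentiated. The benzannulation forms the hindered biaryl as an ordinary alkyne substituent and delivers the three oxygens as OH, OSi and OEt. The precursors are a disubstituted alkyne and a commercial four-carbon ring. The forward reaction needs the ketene carbonyl carbon to bond to the aryl-bearing alkyne carbon.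

**5 to ester 2 to salicylate 1.** The alkyne carbon next to oxygen is the former ester carbonyl and the second alkyne carbon comes from CH2Br2 (ester-to-ynolate homologation with 1,2-aryl shift). The isopropyl ether has no benzylic hydrogens to lose to butyllithium, tolerates BF3 and leaves with BCl3.

## Roads not taken

**Alternative 1:** The cut is at C2–C3 and C2''–C3''. Base converts the bis(aryl ester) A2 into the bis(1,3-diketone) A1 by two Baker–Venkataraman acyl shifts. Cyclodehydration gives the biflavone A3, and both C2=C3 bonds are then hydrogenated enantioselectively.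
- Merits: both units grow in the same operations, and every step up to A3 is among the most dependable in flavonoid chemistry. In operations spent on the two pyranone rings it is shorter than the chosen plan, which handles the units one after the other.
- Weak points: A2 presupposes the biaryl, so the hindered coupling at C8'' remains. The acetyl group and the two methyl ethers on ring A'' must be sorted by protecting groups. Both stereocentres depend on asymmetric hydrogenation of two electron-rich flavone double bonds, a reaction prone to over-reduction to flavan-4-ols and to loss of benzyl ethers. Any shortfall in selectivity appears as diastereomers.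
- Comparison: the later chelation-controlled 5''-O-demethylation is no harder than the de-ethylation needed here. The chosen plan sets against the better convergence a biaryl made without coupling, oxygens differentiated by construction, and stereocentres made one at a time by C–C bond formation.

**Alternative 2:** The cut is at C4''–C4a''. The (S)-3-aryloxy-3-arylpropanoic acid A5 is activated with (CF3CO)2O, and the acylium carbon closes ring C'' onto C4a'' to give flavanone A4.
- Merits: the acylation is intramolecular, so only C4a'' can be reached. In this respect it is better than the intermolecular acylation of step 6. C2'' is fixed before the ring closes.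
- Weak points: the stereocentre of A5 is a benzylic aryl ether that must survive a strongly acidic acylation, where ionisation would racemise it or eliminate to the cinnamic acid. Its construction, a Mitsunobu etherification of the hindered C8a'' phenol with a benzylic β-hydroxy ester, competes with elimination. The biaryl still has to be coupled, and unit 1 still has to be grown from the bromide, so the late boron chemistry is not avoided.
- Comparison: the chosen plan accepts a regiochemical question at C4a''. In return the stereocentre is formed under neutral catalytic conditions and never meets strong acid.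

**Alternative 3:** The cut is at O1–C8a and C4–C4a. The alkoxide of the (S)-β-hydroxy ester A7 adds at C8a of 3,5-bis(benzyloxy)benzyne, released from the silyl triflate A8 by CsF, and the aryl anion at C4a acylates the ester to give flavanone A6.
- Merits: ring C of unit 1 forms in one convergent step. C2 comes from a β-hydroxy ester whose configuration can be secured beforehand. The C5 benzyloxy group directs the alkoxide to the right aryne carbon. No boron has to be installed late, which is a real saving over steps 9 and 10 here.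
- Weak points: the benzylic aldolate can undergo retro-aldol cleavage. The aryl anion can be quenched by the acidic α-methylene of the ester before it acylates. A8 costs several steps where chromone 25 costs two. Ring A'' must already be in place (coupled and protected), and unit 2 must then be built in the presence of the base-sensitive unit 1.
- Comparison: the chosen plan sets against the shorter unit-1 construction a key step that settles ring A'' and the biaryl together, and one reaction type of strong precedent for both stereocentres.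

Key step: step 3

Assumption 1: the C3'–C8'' axis (three ortho oxygens, one ortho hydrogen) is taken to rotate at ambient temperature, as the target defines no axial descriptor; intermediates may show rotamers in NMR.

Assumption 2: the (S)-bisphosphine is assumed to deliver the aryl group to the chromone face that gives the (2S)-flavanone, by analogy with the sense known for cyclic enones; if a model addition shows the opposite sense, the (R)-ligand is used in steps 8 and 13.

## Route

Step 1
Reactants: 1 methyl 5-chloro-2-hydroxybenzoate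
Product: 2 methyl 5-chloro-2-(propan-2-yloxy)benzoate
Conditions: 2-bromopropane, K2CO3, DMF, 60 °C
Reagents that add atoms: 2-bromopropane, CC(C)Br
Why: Williamson ether synthesis on the salicylate phenoxide. The isopropyl ether has no benzylic C–H for the organolithium step, is stable to BF3 and is cleaved by BCl3 at the end.

Step 2
Reactants: 2 methyl 5-chloro-2-(propan-2-yloxy)benzoate
Product: 5 ({[5-chloro-2-(propan-2-yloxy)phenyl]ethynyl}oxy)tri(propan-2-yl)silane, via lithium dibromoenolate 3 (not isolated), via lithium ynolate 4 (not isolated)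
Conditions: CH2Br2, LiTMP (from 2,2,6,6-tetramethylpiperidine and n-BuLi), THF, −78 °C; n-BuLi, −78 → 0 °C; TIPSCl, −78 °C → rt
Reagents that add atoms: dibromomethane, BrCBr; chlorotri(propan-2-yl)silane, CC(C)[Si](Cl)(C(C)C)C(C)C
Why: Kowalski ester homologation stopped at the ynolate: LiCHBr2 adds to the ester, enolate 3 undergoes bromine–lithium exchange, and the carbenoid rearranges by 1,2-aryl shift with loss of LiBr to ynolate 4. The bulky chlorosilane silylates 4 on oxygen, and the aryl chloride should not exchange with n-BuLi at these temperatures.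

Step 3
Reactants: 5 ({[5-chloro-2-(propan-2-yloxy)phenyl]ethynyl}oxy)tri(propan-2-yl)silane; 6 3-ethoxycyclobut-2-en-1-one
Product: 11 2-[5-chloro-2-(propan-2-yloxy)phenyl]-5-ethoxy-3-{[tri(propan-2-yl)silyl]oxy}phenol, via ethoxyvinylketene 7 (not isolated), via vinylcyclobutenone 8 (not isolated), via dienylketene 9 (not isolated), via cyclohexadienone 10 (not isolated)
Conditions: 6 (1.2 equiv), toluene, 80 °C then 110 °C, sealed tube
Reagents that add atoms: none
Why: Danheiser benzannulation of a cyclobutenone with a siloxyalkyne. Thermal 4π electrocyclic opening of 6 breaks C6''–C7'' and gives vinylketene 7. Its C=C bond adds [2+2] to the electron-rich alkyne and forms C7''–C8'' and C4a''–C8a'' in the four-membered ring of 8. A second 4π opening gives dienylketene 9. Ring A'' then closes by thermal disrotatory 6π electrocyclisation, which re-forms C6''–C7'' in cyclohexadienone 10, and tautomerisation gives phenol 11. No stereocentre is created. The selectivity needed is the regiochemistry of the [2+2] step, ketene carbonyl carbon to the aryl-bearing alkyne carbon; the polarisation of the ynol ether secures it, since the carbon β to oxygen is the nucleophilic one. The aryl group therefore ends up between the new hydroxyl (C7'') and the siloxy group (C8a''), with the ethoxy group at C5'' and hydrogens at C4a'' and C6''.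

Step 4
Reactants: 11 2-[5-chloro-2-(propan-2-yloxy)phenyl]-5-ethoxy-3-{[tri(propan-2-yl)silyl]oxy}phenol
Product: 12 {2-[5-chloro-2-(propan-2-yloxy)phenyl]-5-ethoxy-3-methoxyphenoxy}tri(propan-2-yl)silane
Conditions: MeI, K2CO3, acetone, reflux
Reagents that add atoms: iodomethane, CI
Why: Williamson methylation of the only free phenol fixes the C7'' methyl ether. The triisopropylsilyl aryl ether should be stable to carbonate in acetone, so C8a''–O stays distinct.

Step 5
Reactants: 12 {2-[5-chloro-2-(propan-2-yloxy)phenyl]-5-ethoxy-3-methoxyphenoxy}tri(propan-2-yl)silane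
Product: 13 2-[5-chloro-2-(propan-2-yloxy)phenyl]-5-ethoxy-3-methoxyphenol
Conditions: TBAF, THF, 0 °C; aq. NH4Cl
Reagents that add atoms: none
Why: Fluoride-induced cleavage of the aryl silyl ether, driven by the Si–F bond, frees only the C8a'' hydroxyl that will become O1''.

Step 6
Reactants: 13 2-[5-chloro-2-(propan-2-yloxy)phenyl]-5-ethoxy-3-methoxyphenol
Product: 15 1-{3-[5-chloro-2-(propan-2-yloxy)phenyl]-6-ethoxy-2-hydroxy-4-methoxyphenyl}ethan-1-one, via difluoroboron chelate 14 (not isolated)
Conditions: AcOH, BF3·OEt2, 70 °C; then MeOH/H2O, 60 °C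
Reagents that add atoms: acetic acid, CC(=O)O
Why: Friedel–Crafts acylation with Fries-type equilibration under BF3, the standard entry to 2-hydroxy-4,6-dialkoxyacetophenones. The ortho-hydroxy ketone is trapped as the six-membered chelate 14, which should favour C4a'' over C6''. Alkyl aryl ethers and the aryl chloride are expected to be inert to BF3.

Step 7
Reactants: 15 1-{3-[5-chloro-2-(propan-2-yloxy)phenyl]-6-ethoxy-2-hydroxy-4-methoxyphenyl}ethan-1-one
Product: 17 8-[5-chloro-2-(propan-2-yloxy)phenyl]-5-ethoxy-7-methoxy-4H-chromen-4-one, via enaminone 16 (not isolated)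
Conditions: DMF-DMA, toluene, 90 °C; then conc. HCl, CH2Cl2, rt
Reagents that add atoms: N,N-dimethylformamide dimethyl acetal, COC(OC)N(C)C
Why: Enaminone route to chromones: the methyl ketone condenses with the formamide acetal, and acid then promotes addition of the phenol and loss of dimethylamine. The added carbon becomes C2''.

Step 8
Reactants: 17 8-[5-chloro-2-(propan-2-yloxy)phenyl]-5-ethoxy-7-methoxy-4H-chromen-4-one; 18 [4-(benzyloxy)phenyl]boronic acid
Product: 19 (2S)-2-[4-(benzyloxy)phenyl]-8-[5-chloro-2-(propan-2-yloxy)phenyl]-5-ethoxy-7-methoxy-2,3-dihydro-4H-chromen-4-one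
Conditions: [Rh(OH)(cod)]2 (cat.), (S)-MeO-F12-BIPHEP [(S)-(6,6'-dimethoxybiphenyl-2,2'-diyl)bis[bis(3,4,5-trifluorophenyl)phosphane]] (cat.), toluene/H2O, 30 °C
Reagents that add atoms: none
Why: Hayashi–Miyaura asymmetric 1,4-addition of an arylboronic acid to a chromone. The aryl–rhodium species with the electron-poor atropisomeric bisphosphine inserts C2''=C3'' on one face and sets C2'' as S by ligand control. Hydrolysis of the rhodium enolate releases the flavanone under neutral conditions, so no retro-oxa-Michael opening is expected; the aryl chloride is inert.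

Step 9
Reactants: 19 (2S)-2-[4-(benzyloxy)phenyl]-8-[5-chloro-2-(propan-2-yloxy)phenyl]-5-ethoxy-7-methoxy-2,3-dihydro-4H-chromen-4-one
Product: 20 (2S)-2-[4-(benzyloxy)phenyl]-5-ethoxy-7-methoxy-8-[2-(propan-2-yloxy)-5-(4,4,5,5-tetramethyl-1,3,2-dioxaborolan-2-yl)phenyl]-2,3-dihydro-4H-chromen-4-one
Conditions: B2pin2, Pd2(dba)3 (cat.), XPhos, KOAc, 1,4-dioxane, 100 °C
Reagents that add atoms: bis(pinacolato)diboron, CC1(C)OB(OC1(C)C)B1OC(C)(C)C(C)(C)O1
Why: Miyaura borylation of an electron-rich aryl chloride with zerovalent palladium and a bulky biarylphosphine. Acetate in an aprotic solvent is a weak enough base that the ketone and C2'' should be tolerated.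

Step 10
Reactants: 20 (2S)-2-[4-(benzyloxy)phenyl]-5-ethoxy-7-methoxy-8-[2-(propan-2-yloxy)-5-(4,4,5,5-tetramethyl-1,3,2-dioxaborolan-2-yl)phenyl]-2,3-dihydro-4H-chromen-4-one
Product: 21 {3-[(2S)-2-[4-(benzyloxy)phenyl]-5-ethoxy-7-methoxy-4-oxo-3,4-dihydro-2H-chromen-8-yl]-4-(propan-2-yloxy)phenyl}boronic acid
Conditions: NaIO4, NH4OAc, acetone/H2O, rt
Reagents that add atoms: water, O
Why: Hydrolysis of the pinacol boronate is driven by periodate cleavage of the released diol under buffered, near-neutral conditions. The free boronic acid allows step 13 to run without added base.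

Step 11
Reactants: 22 1-(2,4,6-trihydroxyphenyl)ethan-1-one
Product: 23 1-[2,4-bis(benzyloxy)-6-hydroxyphenyl]ethan-1-one
Conditions: BnBr (2.1 equiv), K2CO3, acetone, reflux
Reagents that add atoms: benzyl bromide, BrCc1ccccc1
Why: Williamson benzylation. The hydroxyl hydrogen-bonded to the acetyl carbonyl is the least nucleophilic and should stay free for the ring closure.

Step 12
Reactants: 23 1-[2,4-bis(benzyloxy)-6-hydroxyphenyl]ethan-1-one
Product: 25 5,7-bis(benzyloxy)-4H-chromen-4-one, via enaminone 24 (not isolated)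
Conditions: DMF-DMA, toluene, 90 °C; then conc. HCl, CH2Cl2, rt
Reagents that add atoms: N,N-dimethylformamide dimethyl acetal, COC(OC)N(C)C
Why: The same enaminone condensation and acid-promoted cyclisation as in step 7. The added carbon becomes C2 of unit 1.

Step 13
Reactants: 21 {3-[(2S)-2-[4-(benzyloxy)phenyl]-5-ethoxy-7-methoxy-4-oxo-3,4-dihydro-2H-chromen-8-yl]-4-(propan-2-yloxy)phenyl}boronic acid; 25 5,7-bis(benzyloxy)-4H-chromen-4-one
Product: 26 (2S)-5,7-bis(benzyloxy)-2-{3-[(2S)-2-[4-(benzyloxy)phenyl]-5-ethoxy-7-methoxy-4-oxo-3,4-dihydro-2H-chromen-8-yl]-4-(propan-2-yloxy)phenyl}-2,3-dihydro-4H-chromen-4-one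
Conditions: 25 (2 equiv), [Rh(OH)(cod)]2 (cat.), (S)-MeO-F12-BIPHEP (cat.), toluene/H2O, 40 °C
Reagents that add atoms: none
Why: The same Hayashi–Miyaura 1,4-addition with the roles reversed. The ligand alone sets C2 as S, because C2'' is too remote to influence the insertion. The chromone is used in excess so that insertion outruns hydrolysis of the aryl–rhodium species, and the neutral medium protects C2''.

Step 14
Reactants: 26 (2S)-5,7-bis(benzyloxy)-2-{3-[(2S)-2-[4-(benzyloxy)phenyl]-5-ethoxy-7-methoxy-4-oxo-3,4-dihydro-2H-chromen-8-yl]-4-(propan-2-yloxy)phenyl}-2,3-dihydro-4H-chromen-4-one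
Product: 27 (2S)-5,7-dihydroxy-2-{4-hydroxy-3-[(2S)-5-hydroxy-2-(4-hydroxyphenyl)-7-methoxy-4-oxo-3,4-dihydro-2H-chromen-8-yl]phenyl}-2,3-dihydro-4H-chromen-4-one
Conditions: BCl3, C6HMe5, CH2Cl2, −78 → 0 °C; then H2O
Reagents that add atoms: none
Why: Lewis-acid ether cleavage. BCl3 with pentamethylbenzene as cation scavenger removes the benzyl ethers at low temperature and the isopropyl ether near 0 °C, and cleaves the C5'' ethyl ether through the six-membered boron chelate with the C4'' carbonyl. The unchelated C7'' methyl ether is not attacked by BCl3 at these temperatures, and the absence of base should preserve both stereocentres.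

## Compound list

1 | methyl 5-chloro-2-hydroxybenzoate | COC(=O)c1cc(Cl)ccc1O | starting material
2 | methyl 5-chloro-2-(propan-2-yloxy)benzoate | COC(=O)c1cc(Cl)ccc1OC(C)C | intermediate
3 | lithium 2,2-dibromo-1-[5-chloro-2-(propan-2-yloxy)phenyl]ethen-1-olate (not isolated) | [Li+].[O-]C(=C(Br)Br)c1cc(Cl)ccc1OC(C)C | intermediate
4 | lithium 2-[5-chloro-2-(propan-2-yloxy)phenyl]ethyn-1-olate (not isolated) | [Li+].[O-]C#Cc1cc(Cl)ccc1OC(C)C | intermediate
5 | ({[5-chloro-2-(propan-2-yloxy)phenyl]ethynyl}oxy)tri(propan-2-yl)silane | CC(C)Oc1ccc(Cl)cc1C#CO[Si](C(C)C)(C(C)C)C(C)C | intermediate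
6 | 3-ethoxycyclobut-2-en-1-one | CCOC1=CC(=O)C1 | starting material
7 | 3-ethoxybuta-1,3-dien-1-one (not isolated) | CCOC(=C)C=C=O | intermediate
8 | 2-[5-chloro-2-(propan-2-yloxy)phenyl]-4-(1-ethoxyethenyl)-3-{[tri(propan-2-yl)silyl]oxy}cyclobut-2-en-1-one (racemic, not isolated) | O=C1C(c2cc(Cl)ccc2OC(C)C)=C(O[Si](C(C)C)(C(C)C)C(C)C)C1C(=C)OCC | intermediate
9 | (3E)-2-[5-chloro-2-(propan-2-yloxy)phenyl]-5-ethoxy-3-{[tri(propan-2-yl)silyl]oxy}hexa-1,3,5-trien-1-one (not isolated) | O=C=C(c1cc(Cl)ccc1OC(C)C)/C(O[Si](C(C)C)(C(C)C)C(C)C)=C\C(=C)OCC | intermediate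
10 | 2-[5-chloro-2-(propan-2-yloxy)phenyl]-5-ethoxy-3-{[tri(propan-2-yl)silyl]oxy}cyclohexa-2,4-dien-1-one (not isolated) | O=C1CC(OCC)=CC(O[Si](C(C)C)(C(C)C)C(C)C)=C1c1cc(Cl)ccc1OC(C)C | intermediate
11 | 2-[5-chloro-2-(propan-2-yloxy)phenyl]-5-ethoxy-3-{[tri(propan-2-yl)silyl]oxy}phenol | CCOc1cc(O)c(-c2cc(Cl)ccc2OC(C)C)c(O[Si](C(C)C)(C(C)C)C(C)C)c1 | intermediate
12 | {2-[5-chloro-2-(propan-2-yloxy)phenyl]-5-ethoxy-3-methoxyphenoxy}tri(propan-2-yl)silane | CCOc1cc(OC)c(-c2cc(Cl)ccc2OC(C)C)c(O[Si](C(C)C)(C(C)C)C(C)C)c1 | intermediate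
13 | 2-[5-chloro-2-(propan-2-yloxy)phenyl]-5-ethoxy-3-methoxyphenol | CCOc1cc(O)c(-c2cc(Cl)ccc2OC(C)C)c(OC)c1 | intermediate
14 | O,O'-difluoroboron chelate of ketone 15, boron bridging the phenolic and the carbonyl oxygen (not isolated) | CC1=[O+][B-](F)(F)Oc2c(-c3cc(Cl)ccc3OC(C)C)c(OC)cc(OCC)c12 | intermediate
15 | 1-{3-[5-chloro-2-(propan-2-yloxy)phenyl]-6-ethoxy-2-hydroxy-4-methoxyphenyl}ethan-1-one | CC(=O)c1c(O)c(-c2cc(Cl)ccc2OC(C)C)c(OC)cc1OCC | intermediate
16 | (2E)-1-{3-[5-chloro-2-(propan-2-yloxy)phenyl]-6-ethoxy-2-hydroxy-4-methoxyphenyl}-3-(dimethylamino)prop-2-en-1-one (not isolated) | CN(C)/C=C/C(=O)c1c(O)c(-c2cc(Cl)ccc2OC(C)C)c(OC)cc1OCC | intermediate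
17 | 8-[5-chloro-2-(propan-2-yloxy)phenyl]-5-ethoxy-7-methoxy-4H-chromen-4-one | O=c1ccoc2c(-c3cc(Cl)ccc3OC(C)C)c(OC)cc(OCC)c12 | intermediate
18 | [4-(benzyloxy)phenyl]boronic acid | OB(O)c1ccc(OCc2ccccc2)cc1 | starting material
19 | (2S)-2-[4-(benzyloxy)phenyl]-8-[5-chloro-2-(propan-2-yloxy)phenyl]-5-ethoxy-7-methoxy-2,3-dihydro-4H-chromen-4-one | COc1cc(OCC)c2c(c1-c1cc(Cl)ccc1OC(C)C)O[C@H](c1ccc(OCc3ccccc3)cc1)CC2=O | intermediate
20 | (2S)-2-[4-(benzyloxy)phenyl]-5-ethoxy-7-methoxy-8-[2-(propan-2-yloxy)-5-(4,4,5,5-tetramethyl-1,3,2-dioxaborolan-2-yl)phenyl]-2,3-dihydro-4H-chromen-4-one | COc1cc(OCC)c2c(c1-c1cc(B3OC(C)(C)C(C)(C)O3)ccc1OC(C)C)O[C@H](c1ccc(OCc3ccccc3)cc1)CC2=O | intermediate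
21 | {3-[(2S)-2-[4-(benzyloxy)phenyl]-5-ethoxy-7-methoxy-4-oxo-3,4-dihydro-2H-chromen-8-yl]-4-(propan-2-yloxy)phenyl}boronic acid | COc1cc(OCC)c2c(c1-c1cc(B(O)O)ccc1OC(C)C)O[C@H](c1ccc(OCc3ccccc3)cc1)CC2=O | intermediate
22 | 1-(2,4,6-trihydroxyphenyl)ethan-1-one | CC(=O)c1c(O)cc(O)cc1O | starting material
23 | 1-[2,4-bis(benzyloxy)-6-hydroxyphenyl]ethan-1-one | CC(=O)c1c(O)cc(OCc2ccccc2)cc1OCc1ccccc1 | intermediate
24 | (2E)-1-[2,4-bis(benzyloxy)-6-hydroxyphenyl]-3-(dimethylamino)prop-2-en-1-one (not isolated) | CN(C)/C=C/C(=O)c1c(O)cc(OCc2ccccc2)cc1OCc1ccccc1 | intermediate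
25 | 5,7-bis(benzyloxy)-4H-chromen-4-one | O=c1ccoc2cc(OCc3ccccc3)cc(OCc3ccccc3)c12 | intermediate
26 | (2S)-5,7-bis(benzyloxy)-2-{3-[(2S)-2-[4-(benzyloxy)phenyl]-5-ethoxy-7-methoxy-4-oxo-3,4-dihydro-2H-chromen-8-yl]-4-(propan-2-yloxy)phenyl}-2,3-dihydro-4H-chromen-4-one | COc1cc(OCC)c2c(c1-c1cc([C@@H]3CC(=O)c4c(OCc5ccccc5)cc(OCc5ccccc5)cc4O3)ccc1OC(C)C)O[C@H](c1ccc(OCc3ccccc3)cc1)CC2=O | intermediate
27 | (2S)-5,7-dihydroxy-2-{4-hydroxy-3-[(2S)-5-hydroxy-2-(4-hydroxyphenyl)-7-methoxy-4-oxo-3,4-dihydro-2H-chromen-8-yl]phenyl}-2,3-dihydro-4H-chromen-4-one | COc1cc(O)c2c(c1-c1cc([C@@H]3CC(=O)c4c(O)cc(O)cc4O3)ccc1O)O[C@H](c1ccc(O)cc1)CC2=O | target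

## Step count and least certain steps

Total step count: 14. Longest linear sequence: 12 (steps 1–10, 13 and 14; steps 11 and 12 make the side fragment 25).

**Step 3 (key step).** The vinylogous-ester character of 6 may raise the barrier of the first 4π opening above what the siloxyalkyne tolerates. The ortho-substituted aryl alkyne may also add slowly, so that ketene dimerisation and O-acylation of the product phenol by the vinylketene compete.
- Fallback: generate the same vinylketene at room temperature by 1,4-dehydrochlorination. Commercial ethyl (2E)-3-ethoxybut-2-enoate would be saponified to (2E)-3-ethoxybut-2-enoic acid F1 and converted with oxalyl chloride into (2E)-3-ethoxybut-2-enoyl chloride F2.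
- Slow addition of Et3N to F2 in the presence of 5 should give vinylketene 7 and, by [2+2] addition, vinylcyclobutenone 8, which is then heated in toluene to 11.
- It sets out from 5 and rejoins the route at 8.

**Step 2.** The carbenoid may rearrange incompletely, excess butyllithium may attack the chloroarene on warming (ortho-metalation and aryne formation), or silylation may occur on carbon.
- Fallback: reach ynolate 4 by oxidation of an acetylide. Ester 2 would be reduced with LiAlH4 to [5-chloro-2-(propan-2-yloxy)phenyl]methanol F3 and oxidised with MnO2 to 5-chloro-2-(propan-2-yloxy)benzaldehyde F4.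
- Ohira–Bestmann homologation (dimethyl (1-diazo-2-oxopropyl)phosphonate, K2CO3, MeOH) gives 4-chloro-2-ethynyl-1-(propan-2-yloxy)benzene F5.
- Deprotonation with LiHMDS and oxidation with lithium tert-butyl peroxide give ynolate 4, which is silylated with TIPSCl to 5.
- It sets out from 2 and rejoins at 4.

**Step 6.** The C8a'' hydroxyl is flanked by the aryl group and may be slow to acylate and chelate, so acylation could drift to C6'', para to the hydroxyl; prolonged heating with BF3 could also start to cleave ethers.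
- Fallback: magnesium-mediated ortho-formylation of 13 (MgCl2, Et3N, paraformaldehyde, MeCN, reflux), which is strictly ortho through the magnesium phenoxide, gives 3-[5-chloro-2-(propan-2-yloxy)phenyl]-6-ethoxy-2-hydroxy-4-methoxybenzaldehyde F6.
- Addition of MeMgBr gives 2-[5-chloro-2-(propan-2-yloxy)phenyl]-5-ethoxy-6-(1-hydroxyethyl)-3-methoxyphenol F7, and oxidation of the benzylic alcohol with MnO2 gives 15.
- It sets out from 13 and rejoins at 15.

**Step 9.** Oxidative addition into the electron-rich chloride may be slow, and long exposure to acetate at 100 °C may erode C2'' by enolisation and retro-oxa-Michael opening.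
- Fallback: borylate before any stereocentre exists and mask the boron. Chromone 17 with (pin)B–B(dan) (Pd2(dba)3, XPhos, KOAc, dioxane) gives 8-[5-(2,3-dihydro-1H-naphtho[1,8-de][1,3,2]diazaborinin-2-yl)-2-(propan-2-yloxy)phenyl]-5-ethoxy-7-methoxy-4H-chromen-4-one F8.
- The rhodium-catalysed addition of 18 under the conditions of step 8, in which the diaminonaphthalene-protected boron does not transmetalate, gives (2S)-2-[4-(benzyloxy)phenyl]-8-[5-(2,3-dihydro-1H-naphtho[1,8-de][1,3,2]diazaborinin-2-yl)-2-(propan-2-yloxy)phenyl]-5-ethoxy-7-methoxy-2,3-dihydro-4H-chromen-4-one F9.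
- Aqueous HCl in THF releases boronic acid 21.
- It sets out from 17 and rejoins at 21.

**Step 14.** Cleavage of the chelated ethyl ether is expected to be slower than loss of benzyl and isopropyl. Forcing it could open the flavanone rings to chalcones, with loss of configuration, or begin to cleave the C7'' methyl ether.
- Fallback: exchange the ethyl group where no stereocentre is at risk. Chromone 17 with BCl3 (0 °C → rt) gives 8-(5-chloro-2-hydroxyphenyl)-5-hydroxy-7-methoxy-4H-chromen-4-one F10, and BnBr with K2CO3 in DMF gives 5-(benzyloxy)-8-[2-(benzyloxy)-5-chlorophenyl]-7-methoxy-4H-chromen-4-one F11.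
- The conditions of steps 8, 9, 10 and 13 then lead through (2S)-5-(benzyloxy)-2-[4-(benzyloxy)phenyl]-8-[2-(benzyloxy)-5-chlorophenyl]-7-methoxy-2,3-dihydro-4H-chromen-4-one F12, its pinacol boronate F13 and the boronic acid F14 to the pentabenzyl biflavanone F15.
- Hydrogenolysis of F15 (H2, palladium on carbon, EtOAc/MeOH) gives 27.
- It sets out from 17 and rejoins at 27.

## Further compounds

F1 | step 3 | (2E)-3-ethoxybut-2-enoic acid | CCO/C(C)=C/C(=O)O
F2 | step 3 | (2E)-3-ethoxybut-2-enoyl chloride | CCO/C(C)=C/C(=O)Cl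
F3 | step 2 | [5-chloro-2-(propan-2-yloxy)phenyl]methanol | OCc1cc(Cl)ccc1OC(C)C
F4 | step 2 | 5-chloro-2-(propan-2-yloxy)benzaldehyde | O=Cc1cc(Cl)ccc1OC(C)C
F5 | step 2 | 4-chloro-2-ethynyl-1-(propan-2-yloxy)benzene | C#Cc1cc(Cl)ccc1OC(C)C
F6 | step 6 | 3-[5-chloro-2-(propan-2-yloxy)phenyl]-6-ethoxy-2-hydroxy-4-methoxybenzaldehyde | O=Cc1c(O)c(-c2cc(Cl)ccc2OC(C)C)c(OC)cc1OCC
F7 | step 6 | 2-[5-chloro-2-(propan-2-yloxy)phenyl]-5-ethoxy-6-(1-hydroxyethyl)-3-methoxyphenol (racemic) | CC(O)c1c(O)c(-c2cc(Cl)ccc2OC(C)C)c(OC)cc1OCC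
F8 | step 9 | 8-[5-(2,3-dihydro-1H-naphtho[1,8-de][1,3,2]diazaborinin-2-yl)-2-(propan-2-yloxy)phenyl]-5-ethoxy-7-methoxy-4H-chromen-4-one | O=c1ccoc2c(-c3cc(B4Nc5cccc6cccc(N4)c56)ccc3OC(C)C)c(OC)cc(OCC)c12
F9 | step 9 | (2S)-2-[4-(benzyloxy)phenyl]-8-[5-(2,3-dihydro-1H-naphtho[1,8-de][1,3,2]diazaborinin-2-yl)-2-(propan-2-yloxy)phenyl]-5-ethoxy-7-methoxy-2,3-dihydro-4H-chromen-4-one | COc1cc(OCC)c2c(c1-c1cc(B3Nc4cccc5cccc(N3)c45)ccc1OC(C)C)O[C@H](c1ccc(OCc3ccccc3)cc1)CC2=O
F10 | step 14 | 8-(5-chloro-2-hydroxyphenyl)-5-hydroxy-7-methoxy-4H-chromen-4-one | O=c1ccoc2c(-c3cc(Cl)ccc3O)c(OC)cc(O)c12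
F11 | step 14 | 5-(benzyloxy)-8-[2-(benzyloxy)-5-chlorophenyl]-7-methoxy-4H-chromen-4-one | O=c1ccoc2c(-c3cc(Cl)ccc3OCc3ccccc3)c(OC)cc(OCc3ccccc3)c12
F12 | step 14 | (2S)-5-(benzyloxy)-2-[4-(benzyloxy)phenyl]-8-[2-(benzyloxy)-5-chlorophenyl]-7-methoxy-2,3-dihydro-4H-chromen-4-one | COc1cc(OCc3ccccc3)c2c(c1-c1cc(Cl)ccc1OCc1ccccc1)O[C@H](c1ccc(OCc3ccccc3)cc1)CC2=O
F13 | step 14 | (2S)-5-(benzyloxy)-2-[4-(benzyloxy)phenyl]-8-[2-(benzyloxy)-5-(4,4,5,5-tetramethyl-1,3,2-dioxaborolan-2-yl)phenyl]-7-methoxy-2,3-dihydro-4H-chromen-4-one | COc1cc(OCc3ccccc3)c2c(c1-c1cc(B3OC(C)(C)C(C)(C)O3)ccc1OCc1ccccc1)O[C@H](c1ccc(OCc3ccccc3)cc1)CC2=O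
F14 | step 14 | {4-(benzyloxy)-3-[(2S)-5-(benzyloxy)-2-[4-(benzyloxy)phenyl]-7-methoxy-4-oxo-3,4-dihydro-2H-chromen-8-yl]phenyl}boronic acid | COc1cc(OCc3ccccc3)c2c(c1-c1cc(B(O)O)ccc1OCc1ccccc1)O[C@H](c1ccc(OCc3ccccc3)cc1)CC2=O
F15 | step 14 | (2S)-5,7-bis(benzyloxy)-2-{4-(benzyloxy)-3-[(2S)-5-(benzyloxy)-2-[4-(benzyloxy)phenyl]-7-methoxy-4-oxo-3,4-dihydro-2H-chromen-8-yl]phenyl}-2,3-dihydro-4H-chromen-4-one | COc1cc(OCc3ccccc3)c2c(c1-c1cc([C@@H]3CC(=O)c4c(OCc5ccccc5)cc(OCc5ccccc5)cc4O3)ccc1OCc1ccccc1)O[C@H](c1ccc(OCc3ccccc3)cc1)CC2=O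
A1 | alternative 1 | 1-{3-[2-(benzyloxy)-5-{3-[2,4-bis(benzyloxy)-6-hydroxyphenyl]-3-oxopropanoyl}phenyl]-2-hydroxy-4,6-dimethoxyphenyl}-3-[4-(benzyloxy)phenyl]propane-1,3-dione | COc1cc(OC)c(C(=O)CC(=O)c2ccc(OCc3ccccc3)cc2)c(O)c1-c1cc(C(=O)CC(=O)c2c(O)cc(OCc3ccccc3)cc2OCc2ccccc2)ccc1OCc1ccccc1
A2 | alternative 1 | 2-acetyl-3,5-bis(benzyloxy)phenyl 3-[3-acetyl-2-{[4-(benzyloxy)benzoyl]oxy}-4,6-dimethoxyphenyl]-4-(benzyloxy)benzoate | COc1cc(OC)c(C(C)=O)c(OC(=O)c2ccc(OCc3ccccc3)cc2)c1-c1cc(C(=O)Oc2cc(OCc3ccccc3)cc(OCc3ccccc3)c2C(C)=O)ccc1OCc1ccccc1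
A3 | alternative 1 | 5,7-bis(benzyloxy)-2-{4-(benzyloxy)-3-[2-[4-(benzyloxy)phenyl]-5,7-dimethoxy-4-oxo-4H-chromen-8-yl]phenyl}-4H-chromen-4-one | COc1cc(OC)c2c(c1-c1cc(-c3cc(=O)c4c(OCc5ccccc5)cc(OCc5ccccc5)cc4o3)ccc1OCc1ccccc1)oc(-c1ccc(OCc3ccccc3)cc1)cc2=O
A4 | alternative 2 | (2S)-2-[4-(acetyloxy)phenyl]-8-[2-(benzyloxy)-5-bromophenyl]-5,7-dimethoxy-2,3-dihydro-4H-chromen-4-one | COc1cc(OC)c2c(c1-c1cc(Br)ccc1OCc1ccccc1)O[C@H](c1ccc(OC(C)=O)cc1)CC2=O
A5 | alternative 2 | (3S)-3-[4-(acetyloxy)phenyl]-3-{2-[2-(benzyloxy)-5-bromophenyl]-3,5-dimethoxyphenoxy}propanoic acid | COc1cc(OC)cc(O[C@@H](CC(=O)O)c2ccc(OC(C)=O)cc2)c1-c1cc(Br)ccc1OCc1ccccc1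
A6 | alternative 3 | (2S)-5,7-bis(benzyloxy)-2-{4-(benzyloxy)-3-[2,4-dimethoxy-6-(methoxymethoxy)phenyl]phenyl}-2,3-dihydro-4H-chromen-4-one | COCOc1cc(OC)cc(OC)c1-c1cc([C@@H]2CC(=O)c3c(OCc4ccccc4)cc(OCc4ccccc4)cc3O2)ccc1OCc1ccccc1
A7 | alternative 3 | methyl (3S)-3-{4-(benzyloxy)-3-[2,4-dimethoxy-6-(methoxymethoxy)phenyl]phenyl}-3-hydroxypropanoate | COCOc1cc(OC)cc(OC)c1-c1cc([C@@H](O)CC(=O)OC)ccc1OCc1ccccc1
A8 | alternative 3 | 3,5-bis(benzyloxy)-2-(trimethylsilyl)phenyl trifluoromethanesulfonate | C[Si](C)(C)c1c(OCc2ccccc2)cc(OCc2ccccc2)cc1OS(=O)(=O)C(F)(F)F
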